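**Plan**

Numbering: ring A is the monohydroxy ring (C1 OH, C3 chain, C5 ether O); ring B is the dihydroxy ring (C1′ ether O, C2′ and C4′ OH, C6′ chain); chain carbons run from C1 (on C6′) to C14 (on ring A C3).
Cuts, in retrosynthetic order: three O–CH3 bonds (protecting groups); chain C3–C4, which opens the 20-membered ring; C4=C5 (C4 from iodoform); ring A C3–C14; ring A C5–O; ring B C6′–C1.
Enabling feature: C1–C3 sit on C6′, ortho to the ether oxygen on C1′, so they are an allyl group that a Claisen rearrangement moves from that oxygen to C6′, freeing the oxygen for the diaryl ether. The terminal carbon C3 then becomes a primary alkylborane that meets C4, offered as an iodoalkene, in an intramolecular B-alkyl Suzuki–Miyaura coupling.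
Forward: ring B allylphenol (steps 1–2), diaryl ether to ring A (step 3), the C5–C14 arm by intermolecular B-alkyl Suzuki coupling (step 4), iodoalkene (steps 5–6), ring closure (step 7), hydrogenation and demethylation (steps 8–9). Both aromatic rings are bought.
Stereochemistry: the target has no stereocentre. The only stereo element on the way, the C4=C5 double bond, is removed by hydrogenation, so its geometry has no consequence.

Key step: step 7

Assumption: 2,4-dimethoxyphenol, 1-bromo-3-iodo-5-methoxybenzene and methyl dec-9-enoate are taken as catalogue compounds; methyl ethers are the only protecting groups.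

**Route**

Step 1
Reactants: 1 2,4-dimethoxyphenol; 2 allyl bromide (3-bromoprop-1-ene)
Product: 3 2,4-dimethoxy-1-(prop-2-en-1-yloxy)benzene
Conditions: K2CO3, acetone, reflux
Reagents that add atoms: none
Why: Williamson ether synthesis, in which the phenoxide of an unhindered electron-rich phenol should displace bromide from the allylic halide cleanly at oxygen.

Step 2
Reactants: 3 2,4-dimethoxy-1-(prop-2-en-1-yloxy)benzene
Product: 5 2-allyl-4,6-dimethoxyphenol, via dienone 4 (not isolated)
Conditions: PhNEt2, 200 °C
Reagents that add atoms: none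
Why: Aromatic Claisen rearrangement ([3,3] sigmatropic shift) should deliver the allyl group to the only free ortho carbon, since the other ortho and the para position carry OMe, and dienone 4 tautomerises to the phenol.

Step 3
Reactants: 5 2-allyl-4,6-dimethoxyphenol; 6 1-bromo-3-iodo-5-methoxybenzene
Product: 7 2-(3-bromo-5-methoxyphenoxy)-1,5-dimethoxy-3-(prop-2-en-1-yl)benzene
Conditions: CuI (10 mol%), picolinic acid (20 mol%), K3PO4, DMSO, 80 °C
Reagents that add atoms: none
Why: Ullmann-type C–O coupling with a picolinate-ligated copper catalyst, a system suited to doubly ortho-substituted phenols, should react at C–I well ahead of C–Br, so the bromide is kept for step 4.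

Step 4
Reactants: 7 2-(3-bromo-5-methoxyphenoxy)-1,5-dimethoxy-3-(prop-2-en-1-yl)benzene; 8 methyl dec-9-enoate
Product: 10 methyl 10-{3-[2,4-dimethoxy-6-(prop-2-en-1-yl)phenoxy]-5-methoxyphenyl}decanoate, via alkylborane 9 (not isolated)
Conditions: 8 (slight excess), 9-BBN, THF, 0 °C to rt; then 7, Pd(dppf)Cl2 (5 mol%), aq. K3PO4, DMF, 50 °C
Reagents that add atoms: none
Why: Intermolecular B-alkyl Suzuki–Miyaura coupling: anti-Markovnikov hydroboration of 8 (ester tolerated) gives primary alkylborane 9, which should couple with the aryl bromide, and because 8 is in excess over 9-BBN no B–H remains to attack the allyl group of 7.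

Step 5
Reactants: 10 methyl 10-{3-[2,4-dimethoxy-6-(prop-2-en-1-yl)phenoxy]-5-methoxyphenyl}decanoate
Product: 12 10-{3-[2,4-dimethoxy-6-(prop-2-en-1-yl)phenoxy]-5-methoxyphenyl}decanal, via aluminium hemiacetal 11 (not isolated)
Conditions: i-Bu2AlH (1.1 equiv), CH2Cl2, −78 °C; then MeOH, aq. potassium sodium tartrate
Reagents that add atoms: none
Why: Partial reduction of an ester with diisobutylaluminium hydride: the tetrahedral aluminium hemiacetal 11 should persist at −78 °C and release the aldehyde only on aqueous work-up, while the alkene and the ethers are inert.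

Step 6
Reactants: 12 10-{3-[2,4-dimethoxy-6-(prop-2-en-1-yl)phenoxy]-5-methoxyphenyl}decanal
Product: 13 2-{3-[(10E)-11-iodoundec-10-en-1-yl]-5-methoxyphenoxy}-1,5-dimethoxy-3-(prop-2-en-1-yl)benzene
Conditions: CrCl2, CHI3, THF, 0 °C to rt
Reagents that add atoms: iodoform (triiodomethane), IC(I)I
Why: Takai olefination: the geminal dichromium species formed from CHI3 and divalent chromium should add to the aldehyde and eliminate to the E iodoalkene without touching the terminal alkene or the aryl ethers, and any Z isomer can be carried along because the double bond is hydrogenated later.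

Step 7
Reactants: 13 2-{3-[(10E)-11-iodoundec-10-en-1-yl]-5-methoxyphenoxy}-1,5-dimethoxy-3-(prop-2-en-1-yl)benzene
Product: 15 (4E)-4,5-didehydro tri-O-methyl ether of the target macrocycle, via alkylborane 14 (not isolated)
Conditions: 9-BBN, THF, rt; then H2O; then syringe-pump addition to Pd(dppf)Cl2 (20 mol%), AsPh3 (20 mol%), Cs2CO3, DMF/THF/H2O, 50 °C, final 1 mM
Reagents that add atoms: none
Why: 9-BBN should add across the allyl C2=C3 bond anti-Markovnikov to give primary alkylborane 14 with boron on C3, after which zerovalent palladium (formed in the flask from Pd(dppf)Cl2) inserts into the C4–I bond with retention of geometry, the base turns the borane into a borate that hands C3 to palladium, and reductive elimination forms the C3–C4 bond. The closest known reaction type is the intramolecular B-alkyl Suzuki–Miyaura macrocyclization of a substrate carrying a terminal alkene and an iodoalkene. The single ring formed is the 20-membered ring (14 chain carbons, C6′ and C1′ of ring B, the ether oxygen, and C5, C4 and C3 of ring A), closed through a 21-membered palladacycle in the endo sense, so that C4=C5 lies inside the ring. No stereocentre is created, and the E double bond is carried over unchanged and removed in step 8. The step needs chemoselective and regioselective hydroboration, which the bulk of 9-BBN secures (the monosubstituted alkene reacts at its CH2 end, while the iodoalkene, the arenes and the ethers do not), and ring closure ahead of chain growth, which slow addition to high dilution secures, helped by the diaryl ether hinge that already holds the two chain ends within reach. β-Hydride elimination from the alkylpalladium should be held back by the wide bite angle of dppf and by AsPh3, which speeds transmetalation.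

Step 8
Reactants: 15 (4E)-4,5-didehydro tri-O-methyl ether of the target macrocycle
Product: 16 tri-O-methyl ether of the target macrocycle
Conditions: H2 (1 atm), 10% Pd/C, EtOAc, rt
Reagents that add atoms: none
Why: Heterogeneous catalytic hydrogenation should saturate the disubstituted ring alkene, while aryl methyl ethers and the diaryl ether are inert at 1 atm and room temperature.

Step 9
Reactants: 16 tri-O-methyl ether of the target macrocycle
Product: 18 CNP0173380.0 (target), via tris(dibromoboryl) ether 17 (not isolated)
Conditions: BBr3 (excess), CH2Cl2, −78 °C to rt; then H2O, 0 °C, under argon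
Reagents that add atoms: none
Why: Lewis-acid demethylation of aryl methyl ethers with BBr3 (boron binds oxygen, bromide attacks the methyl carbon) should cleave all three O–CH3 bonds, the diaryl ether has no alkyl C–O bond to lose, and hydrolysis of 17 frees the three phenols.

**Compound list**

1 | 2,4-dimethoxyphenol | COc1ccc(O)c(OC)c1 | starting material
2 | allyl bromide (3-bromoprop-1-ene) | C=CCBr | starting material
3 | 2,4-dimethoxy-1-(prop-2-en-1-yloxy)benzene | COc1ccc(OCC=C)c(OC)c1 | intermediate
4 | 6-allyl-2,4-dimethoxycyclohexa-2,4-dien-1-one (racemic, transient) | O=C1C(OC)=CC(OC)=CC1CC=C | intermediate (not isolated)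
5 | 2-allyl-4,6-dimethoxyphenol | COc1cc(CC=C)c(O)c(OC)c1 | intermediate
6 | 1-bromo-3-iodo-5-methoxybenzene | COc1cc(Br)cc(I)c1 | starting material
7 | 2-(3-bromo-5-methoxyphenoxy)-1,5-dimethoxy-3-(prop-2-en-1-yl)benzene | COc1cc(Br)cc(Oc2c(CC=C)cc(OC)cc2OC)c1 | intermediate
8 | methyl dec-9-enoate | C=CCCCCCCCC(=O)OC | starting material
9 | methyl 10-(9-borabicyclo[3.3.1]nonan-9-yl)decanoate | COC(=O)CCCCCCCCCB1C2CCCC1CCC2 | intermediate (not isolated)
10 | methyl 10-{3-[2,4-dimethoxy-6-(prop-2-en-1-yl)phenoxy]-5-methoxyphenyl}decanoate | COC(=O)CCCCCCCCCc1cc(OC)cc(Oc2c(CC=C)cc(OC)cc2OC)c1 | intermediate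
11 | diisobutyl[(1-methoxy-10-{3-[2,4-dimethoxy-6-(prop-2-en-1-yl)phenoxy]-5-methoxyphenyl}decyl)oxy]alumane (racemic at the hemiacetal carbon) | COC(CCCCCCCCCc1cc(OC)cc(Oc2c(CC=C)cc(OC)cc2OC)c1)O[Al](CC(C)C)CC(C)C | intermediate (not isolated)
12 | 10-{3-[2,4-dimethoxy-6-(prop-2-en-1-yl)phenoxy]-5-methoxyphenyl}decanal | O=CCCCCCCCCCc1cc(OC)cc(Oc2c(CC=C)cc(OC)cc2OC)c1 | intermediate
13 | 2-{3-[(10E)-11-iodoundec-10-en-1-yl]-5-methoxyphenoxy}-1,5-dimethoxy-3-(prop-2-en-1-yl)benzene | I/C=C/CCCCCCCCCc1cc(OC)cc(Oc2c(CC=C)cc(OC)cc2OC)c1 | intermediate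
14 | 9-[3-(2-{3-[(10E)-11-iodoundec-10-en-1-yl]-5-methoxyphenoxy}-3,5-dimethoxyphenyl)propyl]-9-borabicyclo[3.3.1]nonane | I/C=C/CCCCCCCCCc1cc(OC)cc(Oc2c(CCCB3C4CCCC3CCC4)cc(OC)cc2OC)c1 | intermediate (not isolated)
15 | (4E)-4,5-didehydro tri-O-methyl ether of the target: 20-membered ring in which ring A (C1 OMe, C3 chain, C5 O) and ring B (C1′ O, C2′ and C4′ OMe, C6′ chain) are joined by the ether oxygen and by the chain CH2CH2CH2–CH=CH–(CH2)9, E double bond between chain C4 and C5 | COc1cc2cc(c1)Oc1c(OC)cc(OC)cc1CCC/C=C/CCCCCCCCC2 | intermediate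
16 | tri-O-methyl ether of the target: the same ring with a saturated (CH2)14 chain | COc1cc2cc(c1)Oc1c(OC)cc(OC)cc1CCCCCCCCCCCCCC2 | intermediate
17 | tris(O-dibromoboryl) derivative of the target (OBBr2 on ring A C1 and on ring B C2′ and C4′) | BrB(Br)Oc1cc2cc(c1)Oc1c(OB(Br)Br)cc(OB(Br)Br)cc1CCCCCCCCCCCCCC2 | intermediate (not isolated)
18 | CNP0173380.0: 20-membered diaryl ether macrocycle, ring A with OH on C1, ring B with OH on C2′ and C4′, (CH2)14 chain from C6′ to ring A C3, no stereocentre | Oc1cc2cc(c1)Oc1c(O)cc(O)cc1CCCCCCCCCCCCCC2 | target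

**Count**

Total step count: 9.
Longest linear sequence: 9 steps (1 to 18; compounds 2, 6 and 8 are bought and enter directly).

**Steps most likely to fail**

Step 7. Chain growth between two molecules may outrun ring closure, and the alkyl group may be lost from boron or palladium (protodeboronation, β-hydride elimination) before the C3–C4 bond forms. The fallback sets out from 13 and comes back at 16; it closes the same bond by a Nozaki–Hiyama–Kishi reaction instead of a cross-coupling. Hydroboration of 13 with 9-BBN followed by oxidation with NaBO3·4H2O should give the primary alcohol 3-(2-{3-[(10E)-11-iodoundec-10-en-1-yl]-5-methoxyphenoxy}-3,5-dimethoxyphenyl)propan-1-ol F1. Dess–Martin oxidation (NaHCO3, CH2Cl2) should give the aldehyde 3-(2-{3-[(10E)-11-iodoundec-10-en-1-yl]-5-methoxyphenoxy}-3,5-dimethoxyphenyl)propanal F2. CrCl2 with catalytic NiCl2 in DMSO/THF at high dilution should turn the C4–I bond into an alkenylchromium species (trivalent chromium) that adds to the C3 aldehyde and closes the 20-membered ring as the racemic (4E)-3-hydroxy-4,5-didehydro tri-O-methyl macrocycle F3. Hydrogenation (H2, Pd/C, EtOAc) should give the racemic 3-hydroxy tri-O-methyl macrocycle F4. NaH, CS2 and MeI in THF should give the O-(tri-O-methyl macrocycle C3-yl) S-methyl dithiocarbonate F5, and Barton–McCombie deoxygenation (Bu3SnH, AIBN, toluene, reflux) should then deliver 16.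

Step 3. C–O bond formation at the doubly ortho-substituted phenoxide may be slow, so that reduction of the aryl iodide and base-induced migration of the allyl double bond into conjugation take over. The fallback sets out from 6 and 5 and comes back at 7; it replaces copper catalysis by metal-free O-arylation with a diaryliodonium salt. Oxidation of 6 with mCPBA and TsOH·H2O in MeCN, followed by 1,3,5-trimethoxybenzene, should give (3-bromo-5-methoxyphenyl)(2,4,6-trimethoxyphenyl)iodonium 4-methylbenzenesulfonate F6. The potassium phenoxide of 5 (KOt-Bu, toluene, rt) should then undergo ligand coupling at the hypervalent iodine, which tolerates ortho-substituted phenols and transfers the less electron-rich 3-bromo-5-methoxyphenyl group to oxygen, giving 7.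

Step 5. The aluminium hemiacetal may break down before the quench, so that a second hydride is delivered and the primary alcohol forms beside the aldehyde. The fallback sets out from 10 and comes back at 12; it reduces fully and re-oxidises. LiAlH4 in THF at 0 °C should give 10-{3-[2,4-dimethoxy-6-(prop-2-en-1-yl)phenoxy]-5-methoxyphenyl}decan-1-ol F7, and Dess–Martin oxidation (or a Swern oxidation) should return 12.

**Further compounds**

F1 | step 7 | 3-(2-{3-[(10E)-11-iodoundec-10-en-1-yl]-5-methoxyphenoxy}-3,5-dimethoxyphenyl)propan-1-ol | I/C=C/CCCCCCCCCc1cc(OC)cc(Oc2c(CCCO)cc(OC)cc2OC)c1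
F2 | step 7 | 3-(2-{3-[(10E)-11-iodoundec-10-en-1-yl]-5-methoxyphenoxy}-3,5-dimethoxyphenyl)propanal | I/C=C/CCCCCCCCCc1cc(OC)cc(Oc2c(CCC=O)cc(OC)cc2OC)c1
F3 | step 7 | (4E)-3-hydroxy-4,5-didehydro tri-O-methyl macrocycle (racemic; OH on chain C3) | COc1cc2cc(c1)Oc1c(OC)cc(OC)cc1CCC(O)/C=C/CCCCCCCCC2
F4 | step 7 | 3-hydroxy tri-O-methyl macrocycle (racemic; OH on chain C3) | COc1cc2cc(c1)Oc1c(OC)cc(OC)cc1CCC(O)CCCCCCCCCCC2
F5 | step 7 | O-(tri-O-methyl macrocycle C3-yl) S-methyl dithiocarbonate (racemic) | COc1cc2cc(c1)Oc1c(OC)cc(OC)cc1CCC(OC(=S)SC)CCCCCCCCCCC2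
F6 | step 3 | (3-bromo-5-methoxyphenyl)(2,4,6-trimethoxyphenyl)iodonium 4-methylbenzenesulfonate | COc1cc(Br)cc([I+]c2c(OC)cc(OC)cc2OC)c1.Cc1ccc(cc1)S([O-])(=O)=O
F7 | step 5 | 10-{3-[2,4-dimethoxy-6-(prop-2-en-1-yl)phenoxy]-5-methoxyphenyl}decan-1-ol | OCCCCCCCCCCc1cc(OC)cc(Oc2c(CC=C)cc(OC)cc2OC)c1
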